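**Retrosynthetic overview**

1. Ring A is attached last: the bond between C2 of pyrrole and the lactam carbon of a spiro-lactam (ring B at the lactam level) is made by a Vilsmeier–Haack-type coupling.
2. The spiro-aminal is made in one step: N-acyliminium spirocyclisation of a 5-ylidene-4-methoxypyrrolin-2-one forms the tetrahydropyran C–O bond and the C–H at the adjacent methine; the ylidene C=C comes from condensing a macrocyclic 2-acylpyrrole ketone with 4-methoxy-3-pyrrolin-2-one.
3. The macrocycle: the CH2–CH2 bond next to C5 of pyrrole ring C is disconnected to a thirteen-membered cyclic secondary amine (CH2–NH–CH2). The twelve-membered ansa ring is thus made by deleting one nitrogen atom from an azacycle that is closed by Staudinger/aza-Wittig condensation and reduction.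
4. Enabling feature: that CH2 is the heterobenzylic carbon on C5 of ring C, para-like to the C2 carbon that carries the ketone. It can be brought in as the aldehyde carbon of pyrrole-2-carbaldehyde, and after loss of N2 it is a stabilised (pyrrol-2-yl)methyl radical that recombines with the primary radical at the other end of the same chain.
5. Stereochemistry and ring order: (S)-gamma-valerolactone supplies the methyl carbinol centre and, by trans-alkylation, the bridge-bearing centre. Rings form in the order ring C (bought), thirteen-membered azacycle, twelve-membered ansa ring, tetrahydropyran with the spiro centre on bought ring B, then ring A.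

Key step: step 6

Remark: compounds 1, 2, 4, 16, 20 and N-(benzyloxy)-N-(pivaloyloxy)-4-(trifluoromethyl)benzamide are taken to be commercially available.

**Route**

Step 1
Reactants: 1 (S)-gamma-valerolactone; 2 1-chloro-6-iodohexane
Product: 3 (3S,5S)-3-(6-chlorohexyl)-5-methyloxolan-2-one
Conditions: LiN(iPr)2, THF, −78 °C; then 2, DMPU, −78 → −40 °C
Reagents that add atoms: none
Why: Lactone enolate alkylation at the iodide end of 2; the electrophile should approach the enolate face anti to the C5 methyl group, so the new C3 stereocenter is set trans to C5 (3S,5S) by 1,3-induction.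

Step 2
Reactants: 4 1H-pyrrole-2-carbaldehyde
Product: 5 6-(dimethylamino)-1-azafulvene dimer (5,10-bis(dimethylamino)-5H,10H-dipyrrolo[1,2-a:1',2'-d]pyrazine)
Conditions: Me2NH (2 M in THF, excess), 4 Å molecular sieves, 25 °C
Reagents that add atoms: dimethylamine, CNC
Why: Condensation of the aldehyde with the secondary amine gives 6-(dimethylamino)-1-azafulvene, which dimerises head-to-tail to the bis-aminal; this masks N–H and CHO and directs lithiation to the free alpha-carbon (the aminal carbons are lost again in step 3).

Step 3
Reactants: 5 6-(dimethylamino)-1-azafulvene dimer; 3 (3S,5S)-3-(6-chlorohexyl)-5-methyloxolan-2-one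
Product: 8 5-[(2S,4S)-2-(6-chlorohexyl)-4-hydroxypentanoyl]-1H-pyrrole-2-carbaldehyde, via dilithiated dimer 6 (not isolated), via bis-acylated dimer 7 (not isolated)
Conditions: t-BuLi (2.2 equiv per 5), THF, −15 °C; then 3 (2 equiv per 5), −78 → 0 °C; then NaOAc, H2O, reflux
Reagents that add atoms: water, O
Why: Directed alpha-lithiation of the azafulvene dimer and addition of the aryllithium to the lactone, which stops at the lithium lactolate, followed by aminal hydrolysis, should give the 5-acylpyrrole-2-carbaldehyde; both stereocenters of 3 are carried through because the lactolate does not enolise and the hydrolysis is near neutral.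

Step 4
Reactants: 8 5-[(2S,4S)-2-(6-chlorohexyl)-4-hydroxypentanoyl]-1H-pyrrole-2-carbaldehyde
Product: 9 5-[(2S,4S)-2-(6-azidohexyl)-4-hydroxypentanoyl]-1H-pyrrole-2-carbaldehyde
Conditions: NaN3, NaI (cat.), DMF, 60 °C
Reagents that add atoms: sodium azide, [Na+].[N-]=[N+]=[N-]
Why: SN2 displacement of the primary chloride by azide; no stereocenter is involved.

Step 5
Reactants: 9 5-[(2S,4S)-2-(6-azidohexyl)-4-hydroxypentanoyl]-1H-pyrrole-2-carbaldehyde
Product: 12 (3S)-3-[(2S)-2-hydroxypropyl]-10,15-diazabicyclo[10.2.1]pentadeca-1(14),12-dien-2-one, via iminophosphorane 10 (not isolated), via macrocyclic imine 11 (not isolated)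
Conditions: PPh3, THF (2 mM), 25 → 60 °C; then NaBH4, MeOH, −20 °C
Reagents that add atoms: none
Why: Staudinger reaction and intramolecular aza-Wittig reaction with the pyrrole aldehyde should close the unstrained thirteen-membered cyclic imine, which NaBH4 reduces faster than the deactivated 2-acylpyrrole ketone; no stereocenter is formed.

Step 6
Reactants: 12 (3S)-3-[(2S)-2-hydroxypropyl]-10,15-diazabicyclo[10.2.1]pentadeca-1(14),12-dien-2-one
Product: 15 (3S)-3-[(2S)-2-hydroxypropyl]-14-azabicyclo[9.2.1]tetradeca-1(13),11-dien-2-one, via N-aminated adduct 13 (not isolated), via isodiazene 14 (not isolated)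
Conditions: N-(benzyloxy)-N-(pivaloyloxy)-4-(trifluoromethyl)benzamide (1.5 equiv), THF, 45 °C
Reagents that add atoms: none
Why: The secondary amine nitrogen of 12 attacks the nitrogen of the anomeric amide and displaces pivalate to give 13, which loses benzyl 4-(trifluoromethyl)benzoate to form the isodiazene 14; loss of N2 from 14 leaves a singlet radical pair, the (5-acylpyrrol-2-yl)methyl radical and the primary alkyl radical, which are the two ends of one chain and recombine to the CH2–CH2 bond. The closest known reaction type is the nitrogen deletion of benzylic secondary amines with this class of reagent, including ring contraction of cyclic benzylic amines, and the older N2-extrusive ring contraction of cyclic diazenes. The twelve-membered ansa ring (the nine-carbon bridge from C2 to C5 of the pyrrole) is closed by in-cage radical recombination inside the thirteen-membered azacycle, a ring contraction by one atom and not an end-to-end macrocyclisation, so high dilution is not needed. No stereocenter is formed, and the centre alpha to the ketone and the carbinol centre are not touched under neutral conditions at 45 °C. The step needs amination at the ring amine only, which is secured because it is the only basic nitrogen (the pyrrole N–H is deactivated by the 2-acyl group and the hydroxyl group is tolerated), and it needs recombination to win over disproportionation or escape, which the tether and the heterobenzylic stabilisation of one partner should favour.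

Step 7
Reactants: 15 (3S)-3-[(2S)-2-hydroxypropyl]-14-azabicyclo[9.2.1]tetradeca-1(13),11-dien-2-one; 16 4-methoxy-1,5-dihydro-2H-pyrrol-2-one
Product: 18 4-methoxy-5-{(3S)-3-[(2S)-2-hydroxypropyl]-14-azabicyclo[9.2.1]tetradeca-1(13),11-dien-2-ylidene}-1,5-dihydro-2H-pyrrol-2-one (E/Z mixture), via bis-silylated pyrrolinone 17 (not isolated)
Conditions: 16 (1.5 equiv), Me3SiOTf, Et3N, CH2Cl2, 0 → 25 °C; then K2CO3, MeOH
Reagents that add atoms: none
Why: Vinylogous Mukaiyama aldol condensation: the silyloxypyrrole 17 attacks through C5 the ketone carbon activated as its O-silylated azafulvenium ion, and loss of silanol gives the 5-ylidene lactam; no stereocenter is formed (the alkene geometry is lost in step 8), and the alpha centre should be shielded because silylation goes to the pyrrole N/O system and not to carbon.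

Step 8
Reactants: 18 the 5-ylidene lactam
Product: 19 spiro-lactam (premarineosin A skeleton with a lactam C=O at the carbon that will carry ring A; R at the spiro carbon, S at the methine bearing ring C, S at the bridge-bearing carbon, S at the methyl carbinol carbon)
Conditions: camphorsulfonic acid (0.2 equiv), 4 Å molecular sieves, CH2Cl2, 25 °C
Reagents that add atoms: none
Why: Protonation of the enamide carbon gives an N-acyliminium ion that the secondary hydroxyl captures in a six-membered spiro-N,O-ketalisation; both events are reversible, so the spiro carbon and the adjacent methine should equilibrate toward the arrangement of the target (ring C and the bridge trans on the tetrahydropyran, aminal C–N anti-periplanar to a ring-oxygen lone pair).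

Step 9
Reactants: 19 spiro-lactam; 20 pyrrole
Product: 21 premarineosin A
Conditions: Tf2O, 2-chloropyridine, CH2Cl2, −78 → 0 °C; then pyrrole (5 equiv), 0 → 25 °C; aq. NaHCO3
Reagents that add atoms: none
Why: Electrophilic amide activation gives the imidoyl triflate, which pyrrole attacks at C2 (Vilsmeier–Haack-type condensation) to give the 5-(pyrrol-2-yl)-2H-pyrrole; no stereocenter is touched, and the aminal should not ionise because its nitrogen is engaged in the imidoyl triflate.

**Compound list**

1 | (S)-gamma-valerolactone, (5S)-5-methyloxolan-2-one | C[C@H]1CCC(=O)O1 | starting material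
2 | 1-chloro-6-iodohexane | ClCCCCCCI | starting material
3 | (3S,5S)-3-(6-chlorohexyl)-5-methyloxolan-2-one | C[C@H]1C[C@H](CCCCCCCl)C(=O)O1 | intermediate
4 | 1H-pyrrole-2-carbaldehyde | O=Cc1ccc[nH]1 | starting material
5 | 6-(dimethylamino)-1-azafulvene dimer | CN(C)C1c2cccn2C(N(C)C)c2cccn12 | intermediate
6 | dilithiated dimer (Li on the free alpha-carbon of each pyrrole ring of 5) | CN(C)C1c2ccc([Li])n2C(N(C)C)c2ccc([Li])n12 | intermediate (not isolated)
7 | bis-acylated dimer (each free alpha-carbon of 5 carries the (2S,4S)-2-(6-chlorohexyl)-4-hydroxypentanoyl group) | CN(C)C1c2ccc(C(=O)[C@@H](CCCCCCCl)C[C@H](C)O)n2C(N(C)C)c2ccc(C(=O)[C@@H](CCCCCCCl)C[C@H](C)O)n12 | intermediate (not isolated)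
8 | 5-[(2S,4S)-2-(6-chlorohexyl)-4-hydroxypentanoyl]-1H-pyrrole-2-carbaldehyde | O=Cc1ccc([nH]1)C(=O)[C@@H](CCCCCCCl)C[C@H](C)O | intermediate
9 | 5-[(2S,4S)-2-(6-azidohexyl)-4-hydroxypentanoyl]-1H-pyrrole-2-carbaldehyde | O=Cc1ccc([nH]1)C(=O)[C@@H](CCCCCCN=[N+]=[N-])C[C@H](C)O | intermediate
10 | iminophosphorane of 9 (N=PPh3 in place of N3) | O=Cc1ccc([nH]1)C(=O)[C@@H](CCCCCCN=P(c1ccccc1)(c1ccccc1)c1ccccc1)C[C@H](C)O | intermediate (not isolated)
11 | macrocyclic imine, (3S)-3-[(2S)-2-hydroxypropyl]-10,15-diazabicyclo[10.2.1]pentadeca-1(14),10,12-trien-2-one | O=C1[C@H](C[C@H](C)O)CCCCCCN=Cc2ccc1[nH]2 | intermediate (not isolated)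
12 | macrocyclic amine, (3S)-3-[(2S)-2-hydroxypropyl]-10,15-diazabicyclo[10.2.1]pentadeca-1(14),12-dien-2-one | O=C1[C@H](C[C@H](C)O)CCCCCCNCc2ccc1[nH]2 | intermediate
13 | N-aminated adduct (N10 of 12 bonded to the nitrogen of N-(benzyloxy)-4-(trifluoromethyl)benzamide) | O=C1[C@H](C[C@H](C)O)CCCCCCN(Cc2ccc1[nH]2)N(OCc1ccccc1)C(=O)c1ccc(cc1)C(F)(F)F | intermediate (not isolated)
14 | isodiazene (1,1-diazene on N10 of 12) | O=C1[C@H](C[C@H](C)O)CCCCCC[N+](=[N-])Cc2ccc1[nH]2 | intermediate (not isolated)
15 | macrocyclic ketone, (3S)-3-[(2S)-2-hydroxypropyl]-14-azabicyclo[9.2.1]tetradeca-1(13),11-dien-2-one | O=C1[C@H](C[C@H](C)O)CCCCCCCc2ccc1[nH]2 | intermediate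
16 | 4-methoxy-1,5-dihydro-2H-pyrrol-2-one | COC1=CC(=O)NC1 | starting material
17 | 4-methoxy-1-(trimethylsilyl)-2-(trimethylsilyloxy)-1H-pyrrole | COc1cc(O[Si](C)(C)C)n([Si](C)(C)C)c1 | intermediate (not isolated)
18 | 5-ylidene lactam (E/Z mixture) | COC1=CC(=O)NC1=C1c2ccc([nH]2)CCCCCCC[C@H]1C[C@H](C)O | intermediate
19 | spiro-lactam | COC1=CC(=O)N[C@]12O[C@@H](C)C[C@@H]1CCCCCCCc3ccc([nH]3)[C@H]12 | intermediate
20 | pyrrole | c1cc[nH]c1 | starting material
21 | premarineosin A | COC1=CC(c2ccc[nH]2)=N[C@]12O[C@@H](C)C[C@@H]1CCCCCCCc3ccc([nH]3)[C@H]12 | target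

**Step count and risks**

Total step count: 9. Longest linear sequence: 8 steps (steps 1, 3, 4, 5, 6, 7, 8, 9 from compound 1; step 2 is a side branch).

Steps most likely to fail:

Step 7. The vinylogous-amide carbonyl of 15 may add the nucleophile too slowly, and enolisation toward the alpha carbon would epimerise the bridge-bearing centre. The fallback sets out from 15 and makes the same C–C bond at the alcohol oxidation level. NaBH4, THF/MeOH, 0 °C should give the pyrrol-2-yl carbinol F3. Sc(OTf)3 (cat.) with 17 (from 16, Me3SiOTf, Et3N), CH2Cl2, −40 → 0 °C should alkylate C5 of the silyloxypyrrole through the azafulvenium ion to the 5-alkyl lactam F4. DDQ, CH2Cl2, 0 °C then dehydrogenates the pyrrolyl–CH–CH(N) unit to 18, where the route is rejoined.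

Step 6. After loss of N2 the radical pair may disproportionate or diffuse apart, or the isodiazene may tautomerise to a hydrazone before it fragments. The fallback closes the same bond by olefination and sets out from 8. PPh3, NaI (cat.), MeCN, reflux should give the phosphonium chloride F1. KN(SiMe3)2 (3.2 equiv, two of them taken up by N–H and O–H), THF, high dilution, −78 → 25 °C should close the ring by intramolecular Wittig reaction to the macrocyclic alkene F2 (CH=CH at the pyrrole, mainly Z). H2, Pd/C, EtOAc then gives 15, where the route is rejoined.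

Step 8. Equilibration may give poor control at the spiro carbon and the adjacent methine, the hydroxyl may instead close a five-membered ether at the pyrrolylic carbon, and reversible alkenylpyrrole formation may erode the bridge-bearing centre. The fallback sets out from 18 and fixes the C–O bond kinetically. PhSeCl, 2,6-lutidine, CH2Cl2, −78 °C should add selenium to the enamide carbon and the hydroxyl to the acyliminium carbon to give the selenide F5. Bu3SnH, AIBN, PhMe, 80 °C then replaces selenium by hydrogen from the less hindered face and gives 19, where the route is rejoined.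

Further compounds
F1 | step 6 | {6-[(1S,3S)-1-(5-formyl-1H-pyrrole-2-carbonyl)-3-hydroxybutyl]hexyl}triphenylphosphonium chloride | O=Cc1ccc([nH]1)C(=O)[C@@H](CCCCCC[P+](c1ccccc1)(c1ccccc1)c1ccccc1)C[C@H](C)O.[Cl-]
F2 | step 6 | macrocyclic alkene, (3S)-3-[(2S)-2-hydroxypropyl]-14-azabicyclo[9.2.1]tetradeca-1(13),9,11-trien-2-one | O=C1[C@H](C[C@H](C)O)CCCCCC=Cc2ccc1[nH]2
F3 | step 7 | pyrrol-2-yl carbinol, (3S)-3-[(2S)-2-hydroxypropyl]-14-azabicyclo[9.2.1]tetradeca-1(13),11-dien-2-ol (epimers at C2) | OC1[C@H](C[C@H](C)O)CCCCCCCc2ccc1[nH]2
F4 | step 7 | 5-alkyl lactam, 4-methoxy-5-{(3S)-3-[(2S)-2-hydroxypropyl]-14-azabicyclo[9.2.1]tetradeca-1(13),11-dien-2-yl}-1,5-dihydro-2H-pyrrol-2-one (epimers at the two new centres) | COC1=CC(=O)NC1C1c2ccc([nH]2)CCCCCCC[C@H]1C[C@H](C)O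
F5 | step 8 | selenide, spiro-lactam 19 with phenylselanyl in place of H at the methine bearing ring C | COC1=CC(=O)NC12O[C@@H](C)C[C@@H]1CCCCCCCc3ccc([nH]3)C12[Se]c1ccccc1
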